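**Plan**

1. Retrosynthesis: after removal of three silyl groups, ring B is cut at C1'–C2', C3'–C4' and C5'–C6' in one [2+2+2] step into a benzofuranyl 1,7-diyne (15) and a prenyl siloxyalkyne (19).
2. Enabling feature: ring B (C1'–C6') is a pentasubstituted benzene fused through C5'–C6' to the dihydropyran ring. Each ring carbon can be written as an alkyne carbon: C1'/C6' and C5'/C4' are the two alkynes of a diyne tethered by CH2–CH2–CMe2–O, and C2'/C3' is the siloxyalkyne.
3. The diyne is cut further at the ynol ether C–O bond (trichloroethylene), at the furan C–O and alkyne–C2 bonds (gem-dibromoalkene plus 2-methylhex-5-yn-2-ol) and at the C7 1,1-dimethylallyl group (Claisen rearrangement of an O-prenyl ether).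
4. Forward order: ring A is elaborated from 2,4,6-trihydroxybenzaldehyde; the furan ring and the alkyne are installed in one pot; the ynol ether is made; ring B and the dihydropyran ring close together in the key step; desilylation ends the route.
5. Stereochemistry: the target has no stereocentre and no configured double bond. Only regiochemistry has to be controlled (Claisen shift to C3, orientation of the siloxyalkyne).

Key step: step 9

Remark: all three phenols are carried as triisopropylsilyl ethers because the route passes through a potassium alkoxide and hot amine, and the tertiary alkyl ethynyl ether 15 is assumed to survive only if made and used cold.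

**Route**

Step 1
Reactants: 1 2,4,6-trihydroxybenzaldehyde
Product: 2 2-hydroxy-4,6-bis(triisopropylsilyloxy)benzaldehyde
Conditions: iPr3SiCl (2.1 equiv), imidazole, DMF, 0 °C → rt
Reagents that add atoms: triisopropylsilyl chloride, CC(C)[Si](Cl)(C(C)C)C(C)C
Why: Silylation of phenols with a chlorosilane and imidazole; the para OH and one ortho OH react, after which the last ortho OH is held in a hydrogen bond to the formyl oxygen and should resist the bulky chlorosilane.

Step 2
Reactants: 2 2-hydroxy-4,6-bis(triisopropylsilyloxy)benzaldehyde; 3 3-methylbut-2-en-1-ol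
Product: 4 2-(3-methylbut-2-enyloxy)-4,6-bis(triisopropylsilyloxy)benzaldehyde
Conditions: PPh3, DIAD, THF, 0 °C → rt
Reagents that add atoms: none
Why: Mitsunobu etherification of the acidic chelated phenol with a primary allylic alcohol under neutral conditions, which avoids carbonate bases that could cleave the formyl-activated silyl ethers and should give O- rather than C-alkylation.

Step 3
Reactants: 4 2-(3-methylbut-2-enyloxy)-4,6-bis(triisopropylsilyloxy)benzaldehyde
Product: 6 2-hydroxy-3-(2-methylbut-3-en-2-yl)-4,6-bis(triisopropylsilyloxy)benzaldehyde, via ortho-dienone 5 (not isolated)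
Conditions: N,N-diethylaniline, 190 °C, sealed tube, argon
Reagents that add atoms: none
Why: Aromatic Claisen rearrangement; the [3,3] shift delivers the allyl unit with inversion to C3, the only free ortho carbon, and the basic solvent should tautomerise dienone 5 to the chelated phenol faster than a second shift to C5 can occur.

Step 4
Reactants: 6 2-hydroxy-3-(2-methylbut-3-en-2-yl)-4,6-bis(triisopropylsilyloxy)benzaldehyde
Product: 7 2-(2,2-dibromovinyl)-6-(2-methylbut-3-en-2-yl)-3,5-bis(triisopropylsilyloxy)phenol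
Conditions: CBr4, PPh3, Et3N, CH2Cl2, 0 °C
Reagents that add atoms: carbon tetrabromide, BrC(Br)(Br)Br
Why: Ramirez dibromoolefination (first half of the Corey–Fuchs sequence), as known for salicylaldehydes with a free hydroxyl; triethylamine takes up the HBr equivalents so that the phenol, silyl ethers and terminal alkene should be left alone.

Step 5
Reactants: 7 2-(2,2-dibromovinyl)-6-(2-methylbut-3-en-2-yl)-3,5-bis(triisopropylsilyloxy)phenol; 8 2-methylhex-5-yn-2-ol
Product: 10 2-methyl-6-[7-(2-methylbut-3-en-2-yl)-4,6-bis(triisopropylsilyloxy)benzofuran-2-yl]hex-5-yn-2-ol, via 2-bromobenzofuran 9 (not isolated)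
Conditions: Pd/C (2 mol% Pd), CuI (4 mol%), P(4-MeOC6H4)3 (8 mol%), iPr2NH, toluene, 100 °C
Reagents that add atoms: none
Why: Tandem copper-catalysed intramolecular Ullmann-type C–O coupling of the phenol with the cis bromide to 9, then palladium-catalysed Sonogashira coupling of 9 with the terminal alkyne; this is a known one-pot route from 2-(2,2-dibromovinyl)phenols to 2-alkynylbenzofurans and tolerates a free tertiary alcohol.

Step 6
Reactants: 10 2-methyl-6-[7-(2-methylbut-3-en-2-yl)-4,6-bis(triisopropylsilyloxy)benzofuran-2-yl]hex-5-yn-2-ol; 11 trichloroethylene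
Product: 12 2-{5-[(E)-1,2-dichlorovinyloxy]-5-methylhex-1-ynyl}-7-(2-methylbut-3-en-2-yl)-4,6-bis(triisopropylsilyloxy)benzofuran
Conditions: KH (1.2 equiv), THF, 0 °C; then Cl2C=CHCl, −50 °C → rt
Reagents that add atoms: none
Why: Trichloroethylene route to alkynyl ether precursors; the potassium alkoxide dehydrochlorinates trichloroethylene to dichloroacetylene and adds to it, anti protonation gives the (E)-1,2-dichlorovinyl ether, and the triisopropylsilyl aryl ethers are expected to resist the hindered alkoxide.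

Step 7
Reactants: 12 2-{5-[(E)-1,2-dichlorovinyloxy]-5-methylhex-1-ynyl}-7-(2-methylbut-3-en-2-yl)-4,6-bis(triisopropylsilyloxy)benzofuran
Product: 15 2-(5-ethynyloxy-5-methylhex-1-ynyl)-7-(2-methylbut-3-en-2-yl)-4,6-bis(triisopropylsilyloxy)benzofuran, via chloroethynyl ether 13 (not isolated), via lithium acetylide 14 (not isolated)
Conditions: n-BuLi (2.3 equiv), THF, −78 → −40 °C; then MeOH, −78 °C; cold work-up, used at once as a solution kept below 0 °C
Reagents that add atoms: none
Why: Standard conversion of a 1,2-dichlorovinyl ether into an alkynyl ether: butyllithium dehydrochlorinates 12 to 13, exchanges chlorine for lithium to give 14, and cold protonation gives the terminal ynol ether, which is kept cold because tertiary alkyl ethynyl ethers lose ketene by a retro-ene reaction on warming.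

Step 8
Reactants: 16 ethyl 4-methylpent-3-enoate
Product: 19 triisopropyl(5-methylhex-4-en-1-ynyloxy)silane, via dibromo enolate 17 (not isolated), via lithium ynolate 18 (not isolated)
Conditions: CH2Br2, LiTMP (lithium 2,2,6,6-tetramethylpiperidide, 2.2 equiv), THF, −78 °C; then n-BuLi, −78 °C → rt; then iPr3SiCl, 0 °C → rt
Reagents that add atoms: dibromomethane, BrCBr; triisopropylsilyl chloride, CC(C)[Si](Cl)(C(C)C)C(C)C
Why: Kowalski ester homologation stopped at the ynolate: dibromomethyllithium adds to the ester, enolate 17 undergoes bromine–lithium exchange and 1,2-shift to ynolate 18, and the hindered chlorosilane should silylate on oxygen to give the siloxyalkyne.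

Step 9
Reactants: 15 2-(5-ethynyloxy-5-methylhex-1-ynyl)-7-(2-methylbut-3-en-2-yl)-4,6-bis(triisopropylsilyloxy)benzofuran; 19 triisopropyl(5-methylhex-4-en-1-ynyloxy)silane
Product: 21 2-[2,2-dimethyl-6-(3-methylbut-2-enyl)-7-(triisopropylsilyloxy)chroman-5-yl]-7-(2-methylbut-3-en-2-yl)-4,6-bis(triisopropylsilyloxy)benzofuran, via rhodacyclopentadiene 20 (not isolated)
Conditions: [Rh(C8H12)2]BF4 (10 mol%), rac-H8-BINAP (10 mol%), activated with H2 then purged with argon, CH2Cl2; 19 (3 equiv); 15 added over 4 h by syringe pump, 0 → 20 °C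
Reagents that add atoms: none
Why: Proposed new method: cationic monovalent rhodium carrying the bisphosphine should bind both alkynes of 15 and couple them oxidatively to rhodacyclopentadiene 20 (trivalent rhodium), which forms C5'–C6' and closes the dihydropyran by a metal-templated six-membered ring closure assisted by the gem-dimethyl group; insertion of siloxyalkyne 19 and reductive elimination then form C1'–C2' and C3'–C4' and close ring B as a formal [2+2+2] cycloaddition. The closest known reaction type is the cationic rhodium/bisphosphine cyclotrimerisation of tethered 1,7-diynes, ynol-ether- and ynamide-linked ones included, with a monoalkyne at room temperature, and alkoxy-substituted alkynes have served as the third alkyne in cobalt-mediated cocyclisations; new here is a siloxyalkyne as the third alkyne combined with a tertiary alkyl ethynyl ether in the diyne. No stereocentre is formed, and the new aryl–benzofuran axis, flanked on the furan side only by O1 and C3–H, is not expected to be configurationally stable. The selectivity needed is the orientation of 19: its oxygen-bearing carbon must bond to the unsubstituted C4' and its prenyl-bearing carbon to C1', which polarity (the electrophilic C–O carbon of 19 meeting the nucleophilic terminal carbon of the ynol ether) and sterics (the OSi(iPr)3 end turning away from the benzofuranyl-substituted metallacycle carbon) should both favour. Excess 19, slow addition of 15 and a temperature not above 20 °C should hold back self-trimerisation of the diyne and loss of ketene from the tertiary ynol ether.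

Step 10
Reactants: 21 2-[2,2-dimethyl-6-(3-methylbut-2-enyl)-7-(triisopropylsilyloxy)chroman-5-yl]-7-(2-methylbut-3-en-2-yl)-4,6-bis(triisopropylsilyloxy)benzofuran
Product: 22 artopetelin C, 2-[7-hydroxy-2,2-dimethyl-6-(3-methylbut-2-enyl)chroman-5-yl]-7-(2-methylbut-3-en-2-yl)benzofuran-4,6-diol
Conditions: Bu4NF (3.5 equiv), AcOH (3.5 equiv), THF, 0 °C, argon
Reagents that add atoms: none
Why: Fluoride-mediated cleavage of the three aryl silyl ethers, buffered with acetic acid so that the electron-rich phenoxides are protonated at once and no acid strong enough to cyclise the prenyl or 1,1-dimethylallyl group onto a neighbouring phenol is present.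

**Compound list**

1 | 2,4,6-trihydroxybenzaldehyde | O=Cc1c(O)cc(O)cc1O | starting material
2 | 2-hydroxy-4,6-bis(triisopropylsilyloxy)benzaldehyde | O=Cc1c(O)cc(O[Si](C(C)C)(C(C)C)C(C)C)cc1O[Si](C(C)C)(C(C)C)C(C)C | intermediate
3 | 3-methylbut-2-en-1-ol | CC(C)=CCO | starting material
4 | 2-(3-methylbut-2-enyloxy)-4,6-bis(triisopropylsilyloxy)benzaldehyde | O=Cc1c(OCC=C(C)C)cc(O[Si](C(C)C)(C(C)C)C(C)C)cc1O[Si](C(C)C)(C(C)C)C(C)C | intermediate
5 | 5-(2-methylbut-3-en-2-yl)-6-oxo-2,4-bis(triisopropylsilyloxy)cyclohexa-1,3-diene-1-carbaldehyde (ortho-dienone, racemic, transient) | O=CC1=C(O[Si](C(C)C)(C(C)C)C(C)C)C=C(O[Si](C(C)C)(C(C)C)C(C)C)C(C(C)(C)C=C)C1=O | intermediate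
6 | 2-hydroxy-3-(2-methylbut-3-en-2-yl)-4,6-bis(triisopropylsilyloxy)benzaldehyde | O=Cc1c(O)c(C(C)(C)C=C)c(O[Si](C(C)C)(C(C)C)C(C)C)cc1O[Si](C(C)C)(C(C)C)C(C)C | intermediate
7 | 2-(2,2-dibromovinyl)-6-(2-methylbut-3-en-2-yl)-3,5-bis(triisopropylsilyloxy)phenol | BrC(Br)=Cc1c(O)c(C(C)(C)C=C)c(O[Si](C(C)C)(C(C)C)C(C)C)cc1O[Si](C(C)C)(C(C)C)C(C)C | intermediate
8 | 2-methylhex-5-yn-2-ol | C#CCCC(C)(C)O | starting material
9 | 2-bromo-7-(2-methylbut-3-en-2-yl)-4,6-bis(triisopropylsilyloxy)benzofuran | Brc1cc2c(O[Si](C(C)C)(C(C)C)C(C)C)cc(O[Si](C(C)C)(C(C)C)C(C)C)c(C(C)(C)C=C)c2o1 | intermediate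
10 | 2-methyl-6-[7-(2-methylbut-3-en-2-yl)-4,6-bis(triisopropylsilyloxy)benzofuran-2-yl]hex-5-yn-2-ol | CC(C)(O)CCC#Cc1cc2c(O[Si](C(C)C)(C(C)C)C(C)C)cc(O[Si](C(C)C)(C(C)C)C(C)C)c(C(C)(C)C=C)c2o1 | intermediate
11 | trichloroethylene | ClC=C(Cl)Cl | starting material
12 | 2-{5-[(E)-1,2-dichlorovinyloxy]-5-methylhex-1-ynyl}-7-(2-methylbut-3-en-2-yl)-4,6-bis(triisopropylsilyloxy)benzofuran | Cl/C=C(/Cl)OC(C)(C)CCC#Cc1cc2c(O[Si](C(C)C)(C(C)C)C(C)C)cc(O[Si](C(C)C)(C(C)C)C(C)C)c(C(C)(C)C=C)c2o1 | intermediate
13 | 2-[5-(chloroethynyloxy)-5-methylhex-1-ynyl]-7-(2-methylbut-3-en-2-yl)-4,6-bis(triisopropylsilyloxy)benzofuran | ClC#COC(C)(C)CCC#Cc1cc2c(O[Si](C(C)C)(C(C)C)C(C)C)cc(O[Si](C(C)C)(C(C)C)C(C)C)c(C(C)(C)C=C)c2o1 | intermediate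
14 | lithium acetylide of 15 | [Li]C#COC(C)(C)CCC#Cc1cc2c(O[Si](C(C)C)(C(C)C)C(C)C)cc(O[Si](C(C)C)(C(C)C)C(C)C)c(C(C)(C)C=C)c2o1 | intermediate
15 | 2-(5-ethynyloxy-5-methylhex-1-ynyl)-7-(2-methylbut-3-en-2-yl)-4,6-bis(triisopropylsilyloxy)benzofuran | C#COC(C)(C)CCC#Cc1cc2c(O[Si](C(C)C)(C(C)C)C(C)C)cc(O[Si](C(C)C)(C(C)C)C(C)C)c(C(C)(C)C=C)c2o1 | intermediate
16 | ethyl 4-methylpent-3-enoate | CCOC(=O)CC=C(C)C | starting material
17 | lithium enolate of 1,1-dibromo-5-methylhex-4-en-2-one | [Li]OC(CC=C(C)C)=C(Br)Br | intermediate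
18 | lithium 5-methylhex-4-en-1-yn-1-olate | [Li]OC#CCC=C(C)C | intermediate
19 | triisopropyl(5-methylhex-4-en-1-ynyloxy)silane | CC(C)=CCC#CO[Si](C(C)C)(C(C)C)C(C)C | intermediate
20 | rhodacyclopentadiene from 15 (bisphosphine on rhodium omitted) | [Rh+]1C(c2cc3c(O[Si](C(C)C)(C(C)C)C(C)C)cc(O[Si](C(C)C)(C(C)C)C(C)C)c(C(C)(C)C=C)c3o2)=C2CCC(C)(C)OC2=C1 | intermediate
21 | 2-[2,2-dimethyl-6-(3-methylbut-2-enyl)-7-(triisopropylsilyloxy)chroman-5-yl]-7-(2-methylbut-3-en-2-yl)-4,6-bis(triisopropylsilyloxy)benzofuran | C=CC(C)(C)c1c(O[Si](C(C)C)(C(C)C)C(C)C)cc(O[Si](C(C)C)(C(C)C)C(C)C)c2cc(-c3c(CC=C(C)C)c(O[Si](C(C)C)(C(C)C)C(C)C)cc4c3CCC(C)(C)O4)oc12 | intermediate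
22 | artopetelin C | C=CC(C)(C)c1c(O)cc(O)c2cc(-c3c(CC=C(C)C)c(O)cc4c3CCC(C)(C)O4)oc12 | target

**Count and risks**

Total step count: 10. Longest linear sequence: 9 steps (steps 1–7, 9 and 10); step 8 is a one-step side branch.

Steps most likely to fail:

Step 9. The siloxyalkyne may insert in the reverse orientation, either alkyne may self-trimerise, the tertiary ynol ether may fragment to ketene before it is consumed, or the cationic metal may ionise the siloxyalkyne. The fallback makes ring B and the dihydropyran by classical arene chemistry and joins them to the benzofuran by Suzuki–Miyaura coupling. It sets out from 9 (isolated by running only the copper half of step 5: CuI, K3PO4, THF, 80 °C, no alkyne) and comes back to the route at 21. Phloroglucinol and 2-methylbut-3-en-2-ol with BF3·OEt2 in dioxane should give 2,2-dimethylchroman-5,7-diol F1. MOMCl and iPr2NEt convert it into 5,7-bis(methoxymethoxy)-2,2-dimethylchroman F2. Lithiation with n-BuLi at C6 (the carbon between the two acetal oxygens), transmetalation with CuBr·SMe2 and alkylation with prenyl bromide should give 5,7-bis(methoxymethoxy)-2,2-dimethyl-6-(3-methylbut-2-enyl)chroman F3. Dilute HCl in methanol at room temperature should free 2,2-dimethyl-6-(3-methylbut-2-enyl)chroman-5,7-diol F4. iPr3SiCl and imidazole should silylate the less hindered 7-OH to give 2,2-dimethyl-6-(3-methylbut-2-enyl)-7-(triisopropylsilyloxy)chroman-5-ol F5, and Tf2O with pyridine then gives 2,2-dimethyl-6-(3-methylbut-2-enyl)-7-(triisopropylsilyloxy)chroman-5-yl trifluoromethanesulfonate F6. Bromide 9 is converted by bromine–lithium exchange (n-BuLi, THF, −78 °C) and 2-isopropoxy-4,4,5,5-tetramethyl-1,3,2-dioxaborolane into 2-[7-(2-methylbut-3-en-2-yl)-4,6-bis(triisopropylsilyloxy)benzofuran-2-yl]-4,4,5,5-tetramethyl-1,3,2-dioxaborolane F7. Coupling of F6 with F7 (Pd(OAc)2, SPhos, K3PO4, toluene–water, 80 °C) should give 21.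

Step 3. The ortho-dienone may undergo a second [3,3] shift to C5 before it tautomerises, which would give the linear prenyl isomer, and the hot phenol may add to its new alkene. The fallback moves the rearrangement to a substrate whose para position is blocked and whose two ortho carbons are equivalent. It sets out from 1 and comes back at 6. Mitsunobu reaction of 1 with 3 (PPh3, DIAD, THF) at the most acidic, non-chelated 4-OH should give 2,6-dihydroxy-4-(3-methylbut-2-enyloxy)benzaldehyde F8. Claisen rearrangement in N,N-diethylaniline can then only end at C3 or the equivalent C5 and should give 2,4,6-trihydroxy-3-(2-methylbut-3-en-2-yl)benzaldehyde F9. iPr3SiCl (2 equiv) and imidazole should silylate the 4-OH and 6-OH and spare the 2-OH, which is both chelated to the formyl group and flanked by the quaternary carbon, to give 6.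

Step 6. The potassium alkoxide may add to the neighbouring aryl alkyne in a 5-exo cyclisation, or may be too hindered to engage trichloroethylene. The fallback reaches the ynol ether without an alkoxide; it sets out from 10 and comes back at 15. Acetic formic anhydride and pyridine should give 2-methyl-6-[7-(2-methylbut-3-en-2-yl)-4,6-bis(triisopropylsilyloxy)benzofuran-2-yl]hex-5-yn-2-yl formate F10. Wittig-type dichloromethylenation of the formate (PPh3, CCl4, THF, 60 °C) should give 2-[5-(2,2-dichlorovinyloxy)-5-methylhex-1-ynyl]-7-(2-methylbut-3-en-2-yl)-4,6-bis(triisopropylsilyloxy)benzofuran F11. n-BuLi under the conditions of step 7 should take F11 through 13 and 14 to 15.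

Further compounds
F1 | step 9 | 2,2-dimethylchroman-5,7-diol | CC1(C)CCc2c(O)cc(O)cc2O1
F2 | step 9 | 5,7-bis(methoxymethoxy)-2,2-dimethylchroman | CC1(C)CCc2c(OCOC)cc(OCOC)cc2O1
F3 | step 9 | 5,7-bis(methoxymethoxy)-2,2-dimethyl-6-(3-methylbut-2-enyl)chroman | CC1(C)CCc2c(OCOC)c(CC=C(C)C)c(OCOC)cc2O1
F4 | step 9 | 2,2-dimethyl-6-(3-methylbut-2-enyl)chroman-5,7-diol | CC1(C)CCc2c(O)c(CC=C(C)C)c(O)cc2O1
F5 | step 9 | 2,2-dimethyl-6-(3-methylbut-2-enyl)-7-(triisopropylsilyloxy)chroman-5-ol | CC1(C)CCc2c(O)c(CC=C(C)C)c(O[Si](C(C)C)(C(C)C)C(C)C)cc2O1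
F6 | step 9 | 2,2-dimethyl-6-(3-methylbut-2-enyl)-7-(triisopropylsilyloxy)chroman-5-yl trifluoromethanesulfonate | CC1(C)CCc2c(OS(=O)(=O)C(F)(F)F)c(CC=C(C)C)c(O[Si](C(C)C)(C(C)C)C(C)C)cc2O1
F7 | step 9 | 2-[7-(2-methylbut-3-en-2-yl)-4,6-bis(triisopropylsilyloxy)benzofuran-2-yl]-4,4,5,5-tetramethyl-1,3,2-dioxaborolane | CC1(C)OB(c2cc3c(O[Si](C(C)C)(C(C)C)C(C)C)cc(O[Si](C(C)C)(C(C)C)C(C)C)c(C(C)(C)C=C)c3o2)OC1(C)C
F8 | step 3 | 2,6-dihydroxy-4-(3-methylbut-2-enyloxy)benzaldehyde | O=Cc1c(O)cc(OCC=C(C)C)cc1O
F9 | step 3 | 2,4,6-trihydroxy-3-(2-methylbut-3-en-2-yl)benzaldehyde | O=Cc1c(O)cc(O)c(C(C)(C)C=C)c1O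
F10 | step 6 | 2-methyl-6-[7-(2-methylbut-3-en-2-yl)-4,6-bis(triisopropylsilyloxy)benzofuran-2-yl]hex-5-yn-2-yl formate | O=COC(C)(C)CCC#Cc1cc2c(O[Si](C(C)C)(C(C)C)C(C)C)cc(O[Si](C(C)C)(C(C)C)C(C)C)c(C(C)(C)C=C)c2o1
F11 | step 6 | 2-[5-(2,2-dichlorovinyloxy)-5-methylhex-1-ynyl]-7-(2-methylbut-3-en-2-yl)-4,6-bis(triisopropylsilyloxy)benzofuran | ClC(Cl)=COC(C)(C)CCC#Cc1cc2c(O[Si](C(C)C)(C(C)C)C(C)C)cc(O[Si](C(C)C)(C(C)C)C(C)C)c(C(C)(C)C=C)c2o1
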